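**Retrosynthetic overview**

1. Target 34 ⇐ desilylation ⇐ C7–C8 B-alkyl Suzuki coupling of the allyl oxanone 31 (as its alkylborane) with the (Z)-β-iodoenone 15.
2. 15 ⇐ anti-hydroiodination of ynone 13 ⇐ Weinreb amide 10 + propynyl Grignard reagent.
3. Key C3–C4 bond: alkenylzirconocene 9 (syn-hydrozirconation of aryl butyne 7, a nucleophilic vinyl carbon) + α-bromo Weinreb amide 8 (α-carbonyl cation, i.e. enolonium equivalent), nickel-catalysed. This sets the E-alkene and gives the skipped unsaturated carbonyl without base.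
4. 31 ⇐ 6-exo alkoxymercuration of dihydroxy ketone 29 ⇐ Ipc-boron aldol (sets C14) of a methyl ketone made from Seebach-alkylated lactic acid acetal (sets C11).
5. Rings: the arene is bought; the only ring built is the oxanone (step 10), closed before the fragments are joined.

Assumption: the side chain is numbered C1 (benzylic CH2) to C15 (CMe2), so C5 is the chain ketone, C11 the quaternary ring carbon, C12 the ring ketone and C14 the carbinol; compounds 1 and 16 (16 is one step from (S)-lactic acid and pivalaldehyde) are taken as purchased.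

**Route**

Step 1
Reactants: 1 4-methoxy-3-methylphenol; 2 chlorotriisopropylsilane
Product: 3 triisopropyl(4-methoxy-3-methylphenoxy)silane
Conditions: iPr3SiCl, imidazole, DMF, rt
Reagents that add atoms: chlorotriisopropylsilane (2), CC(C)[Si](Cl)(C(C)C)C(C)C
Why: Silyl ether formation; the bulky TIPS group masks the phenol through the organometallic and acidic steps and is too hindered to direct lithiation to its own ortho positions.

Step 2
Reactants: 3 triisopropyl(4-methoxy-3-methylphenoxy)silane; 4 1-bromobut-2-yne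
Product: 7 [3-(but-2-yn-1-yl)-4-methoxy-5-methylphenoxy]triisopropylsilane, via aryllithium 5 (not isolated), via arylmagnesium bromide 6 (not isolated)
Conditions: n-BuLi, TMEDA, Et2O, 0 °C to rt; MgBr2·OEt2, THF, −20 °C; CuBr·SMe2 (5 mol %), 4, −20 °C to rt
Reagents that add atoms: 1-bromobut-2-yne (4), CC#CCBr
Why: Methoxy-directed ortho-lithiation at the only free position ortho to OMe, then Li-to-Mg exchange and copper-catalysed SN2 propargylation at the CH2Br carbon, the γ-methyl group disfavouring the SN2′ allene pathway.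

Step 3
Reactants: 7 [3-(but-2-yn-1-yl)-4-methoxy-5-methylphenoxy]triisopropylsilane; 8 2-bromo-N-methoxy-N-methylacetamide
Product: 10 (E)-N-methoxy-5-[2-methoxy-3-methyl-5-(triisopropylsilyloxy)phenyl]-N,3-dimethylpent-3-enamide, via alkenylzirconocene chloride 9 (not isolated)
Conditions: Cp2Zr(H)Cl (1.3 equiv), THF, rt to 40 °C, filtered from excess hydride; 8, NiCl2·DME (5 mol %), 4,4′-di-tert-butyl-2,2′-bipyridine (6 mol %), THF/DMA, 0 °C to rt
Reagents that add atoms: 2-bromo-N-methoxy-N-methylacetamide (8), CON(C)C(=O)CBr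
Why: Proposed new method: syn-hydrozirconation places Zr on the methyl-bearing alkyne carbon (smaller substituent, thermodynamic regioisomer) and so fixes the E geometry, zirconium-to-nickel transmetalation gives an alkenylnickel species, monovalent nickel abstracts bromine from 8 to give the α-amido radical (C4 acting as an α-carbonyl cation or enolonium equivalent instead of an enolate), and radical capture followed by reductive elimination joins C3 and C4, two carbons that are normally both nucleophilic, with retention of alkene geometry and without base, so the β,γ-alkene cannot move into conjugation; closest known reaction type: nickel-catalysed Negishi-type cross-coupling of alkenylzirconocenes with α-bromo ketones.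

Step 4
Reactants: 10 (E)-N-methoxy-5-[2-methoxy-3-methyl-5-(triisopropylsilyloxy)phenyl]-N,3-dimethylpent-3-enamide; 11 prop-1-ynylmagnesium bromide
Product: 13 (E)-8-[2-methoxy-3-methyl-5-(triisopropylsilyloxy)phenyl]-6-methyloct-6-en-2-yn-4-one, via magnesium hemiaminal adduct 12 (not isolated)
Conditions: MeC≡CMgBr, THF, −20 to 0 °C; cold 1 M HCl
Reagents that add atoms: prop-1-ynylmagnesium bromide (11), CC#C[Mg]Br
Why: Weinreb ketone synthesis; the chelated magnesium adduct stops at mono-addition and the weakly basic alkynyl Grignard reagent does not enolise the β,γ-unsaturated amide.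

Step 5
Reactants: 13 (E)-8-[2-methoxy-3-methyl-5-(triisopropylsilyloxy)phenyl]-6-methyloct-6-en-2-yn-4-one; 14 sodium iodide
Product: 15 (2Z,6E)-2-iodo-8-[2-methoxy-3-methyl-5-(triisopropylsilyloxy)phenyl]-6-methylocta-2,6-dien-4-one
Conditions: NaI, AcOH, rt
Reagents that add atoms: sodium iodide (14), [Na+].[I-]
Why: Conjugate hydroiodination of the ynone; iodide adds to the β-carbon and anti protonation gives the (Z)-β-iodoenone with iodine cis to the carbonyl, which fixes the C6–C7 geometry.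

Step 6
Reactants: 16 (2S,5S)-2-tert-butyl-5-methyl-1,3-dioxolan-4-one; 17 allyl bromide
Product: 19 (2S,5R)-2-tert-butyl-5-methyl-5-(prop-2-en-1-yl)-1,3-dioxolan-4-one, via lithium enolate 18 (not isolated)
Conditions: LiN(iPr)2, THF, −78 °C; allyl bromide, −78 to −20 °C
Reagents that add atoms: allyl bromide (17), C=CCBr
Why: Seebach alkylation (self-regeneration of stereocentres); the enolate is alkylated anti to the tert-butyl group, so allyl replaces H with retention and sets C11 as R.

Step 7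
Reactants: 19 (2S,5R)-2-tert-butyl-5-methyl-5-(prop-2-en-1-yl)-1,3-dioxolan-4-one; 20 methyllithium
Product: 22 (R)-3-hydroxy-3-methylhex-5-en-2-one, via lithium hemiketal alkoxide 21 (not isolated)
Conditions: MeLi (1.05 equiv), THF, −78 °C; 1 M HCl, THF, rt
Reagents that add atoms: methyllithium (20), [Li]C
Why: Single nucleophilic addition to the non-enolisable lactone-type carbonyl gives a cyclic lithium hemiketal alkoxide that is stable at −78 °C, and acid work-up collapses it to the α-hydroxy methyl ketone with loss of pivalaldehyde, C11 being untouched.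

Step 8
Reactants: 22 (R)-3-hydroxy-3-methylhex-5-en-2-one; 23 chlorotrimethylsilane
Product: 24 (R)-3-methyl-3-(trimethylsilyloxy)hex-5-en-2-one
Conditions: Me3SiCl, imidazole, DMF, 0 °C
Reagents that add atoms: chlorotrimethylsilane (23), C[Si](C)(C)Cl
Why: Silylation of the tertiary alcohol so that the boron reagent of the next step only enolises the methyl ketone.

Step 9
Reactants: 24 (R)-3-methyl-3-(trimethylsilyloxy)hex-5-en-2-one; 25 methacrolein
Product: 29 (3S,6R)-3,6-dihydroxy-2,6-dimethylnona-1,8-dien-5-one, via boron enolate 26 (not isolated), via boron aldolate 27 (not isolated), via silyl aldol 28 (not isolated)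
Conditions: (+)-Ipc2BCl, Et3N, Et2O, 0 °C; methacrolein, −78 to −20 °C; H2O2, pH 7 buffer, MeOH; citric acid, MeOH, rt
Reagents that add atoms: methacrolein (25), CC(=C)C=O
Why: Paterson boron aldol reaction; the Ipc2B enolate (only the CH3 side can enolise) adds to the Si face of the enal under reagent control to set C14 as S, the fixed C11 centre makes the minor C14 epimer a separable diastereomer, and mild acid then frees the tertiary alcohol.

Step 10
Reactants: 29 (3S,6R)-3,6-dihydroxy-2,6-dimethylnona-1,8-dien-5-one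
Product: 31 (2R,5S)-5-hydroxy-2,6,6-trimethyl-2-(prop-2-en-1-yl)oxan-3-one, via organomercurial 30 (not isolated)
Conditions: Hg(OCOCF3)2 (1.05 equiv), MeCN, −20 to 0 °C; Bu3SnH, AIBN (cat.), THF, rt
Reagents that add atoms: none
Why: Intramolecular alkoxymercuration; the tertiary C11 hydroxyl attacks the mercurinium ion of the 1,1-disubstituted alkene at its tertiary carbon (6-exo, Markovnikov) to close the oxane without touching C11 or C14, and radical demercuration turns CH2Hg into the second methyl group.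

Step 11
Reactants: 31 (2R,5S)-5-hydroxy-2,6,6-trimethyl-2-(prop-2-en-1-yl)oxan-3-one; 15 (2Z,6E)-2-iodo-8-[2-methoxy-3-methyl-5-(triisopropylsilyloxy)phenyl]-6-methylocta-2,6-dien-4-one
Product: 33 (2R,5S)-5-hydroxy-2-{(4Z,8E)-10-[2-methoxy-3-methyl-5-(triisopropylsilyloxy)phenyl]-4,8-dimethyl-6-oxodeca-4,8-dien-1-yl}-2,6,6-trimethyloxan-3-one, via bis-boron adduct 32 (not isolated)
Conditions: 9-BBN (2.2 equiv), THF, 0 °C to rt; H2O, K3PO4, 15, Pd(dppf)Cl2 (5 mol %), AsPh3, DMF, rt
Reagents that add atoms: none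
Why: B-alkyl Suzuki–Miyaura coupling; 9-BBN hydroborates the terminal alkene anti-Markovnikov faster than it reduces the hindered α-quaternary ketone, and the primary alkylborane couples with the (Z)-β-iodoenone with retention of alkene geometry.

Step 12
Reactants: 33 (2R,5S)-5-hydroxy-2-{(4Z,8E)-10-[2-methoxy-3-methyl-5-(triisopropylsilyloxy)phenyl]-4,8-dimethyl-6-oxodeca-4,8-dien-1-yl}-2,6,6-trimethyloxan-3-one
Product: 34 (2R,5S)-5-hydroxy-2-[(4Z,8E)-10-(5-hydroxy-2-methoxy-3-methylphenyl)-4,8-dimethyl-6-oxodeca-4,8-dien-1-yl]-2,6,6-trimethyloxan-3-one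
Conditions: Bu4NF, AcOH (1:1), THF, 0 °C
Reagents that add atoms: none
Why: Fluoride cleavage of the aryl silyl ether, buffered with acetic acid so that the β,γ-unsaturated ketone, the (Z)-enone and the β-hydroxy ketone are not exposed to base.

**Compound list**

1 | 4-methoxy-3-methylphenol | COc1ccc(O)cc1C | starting material
2 | chlorotriisopropylsilane | CC(C)[Si](Cl)(C(C)C)C(C)C | starting material
3 | triisopropyl(4-methoxy-3-methylphenoxy)silane | COc1ccc(O[Si](C(C)C)(C(C)C)C(C)C)cc1C | intermediate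
4 | 1-bromobut-2-yne | CC#CCBr | starting material
5 | [2-methoxy-3-methyl-5-(triisopropylsilyloxy)phenyl]lithium | COc1c(C)cc(O[Si](C(C)C)(C(C)C)C(C)C)cc1[Li] | intermediate
6 | [2-methoxy-3-methyl-5-(triisopropylsilyloxy)phenyl]magnesium bromide | COc1c(C)cc(O[Si](C(C)C)(C(C)C)C(C)C)cc1[Mg]Br | intermediate
7 | [3-(but-2-yn-1-yl)-4-methoxy-5-methylphenoxy]triisopropylsilane | COc1c(C)cc(O[Si](C(C)C)(C(C)C)C(C)C)cc1CC#CC | intermediate
8 | 2-bromo-N-methoxy-N-methylacetamide | CON(C)C(=O)CBr | starting material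
9 | chlorobis(cyclopentadienyl){(E)-4-[2-methoxy-3-methyl-5-(triisopropylsilyloxy)phenyl]but-2-en-2-yl}zirconium | COc1c(C)cc(O[Si](C(C)C)(C(C)C)C(C)C)cc1C/C=C(\C)[Zr](Cl)(C1C=CC=C1)C1C=CC=C1 | intermediate
10 | (E)-N-methoxy-5-[2-methoxy-3-methyl-5-(triisopropylsilyloxy)phenyl]-N,3-dimethylpent-3-enamide | COc1c(C)cc(O[Si](C(C)C)(C(C)C)C(C)C)cc1C/C=C(\C)CC(=O)N(C)OC | intermediate
11 | prop-1-ynylmagnesium bromide | CC#C[Mg]Br | starting material
12 | bromomagnesium alkoxide of the hemiaminal from 10 and 11 (tetrahedral adduct at C5) | COc1c(C)cc(O[Si](C(C)C)(C(C)C)C(C)C)cc1C/C=C(\C)CC(O[Mg]Br)(C#CC)N(C)OC | intermediate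
13 | (E)-8-[2-methoxy-3-methyl-5-(triisopropylsilyloxy)phenyl]-6-methyloct-6-en-2-yn-4-one | COc1c(C)cc(O[Si](C(C)C)(C(C)C)C(C)C)cc1C/C=C(\C)CC(=O)C#CC | intermediate
14 | sodium iodide | [Na+].[I-] | starting material
15 | (2Z,6E)-2-iodo-8-[2-methoxy-3-methyl-5-(triisopropylsilyloxy)phenyl]-6-methylocta-2,6-dien-4-one | COc1c(C)cc(O[Si](C(C)C)(C(C)C)C(C)C)cc1C/C=C(\C)CC(=O)/C=C(/C)I | intermediate
16 | (2S,5S)-2-tert-butyl-5-methyl-1,3-dioxolan-4-one | C[C@@H]1O[C@H](C(C)(C)C)OC1=O | starting material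
17 | allyl bromide (3-bromoprop-1-ene) | C=CCBr | starting material
18 | lithium enolate of 16 (lithium 2-tert-butyl-5-methyl-1,3-dioxol-4-olate, acetal centre unchanged) | CC1=C(O[Li])O[C@@H](C(C)(C)C)O1 | intermediate
19 | (2S,5R)-2-tert-butyl-5-methyl-5-(prop-2-en-1-yl)-1,3-dioxolan-4-one | C=CC[C@@]1(C)O[C@H](C(C)(C)C)OC1=O | intermediate
20 | methyllithium | [Li]C | starting material
21 | lithium (2S,5R)-2-tert-butyl-4,5-dimethyl-5-(prop-2-en-1-yl)-1,3-dioxolan-4-olate (both C4 epimers) | C=CC[C@@]1(C)O[C@H](C(C)(C)C)OC1(C)O[Li] | intermediate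
22 | (R)-3-hydroxy-3-methylhex-5-en-2-one | C=CC[C@@](C)(O)C(C)=O | intermediate
23 | chlorotrimethylsilane | C[Si](C)(C)Cl | starting material
24 | (R)-3-methyl-3-(trimethylsilyloxy)hex-5-en-2-one | C=CC[C@@](C)(O[Si](C)(C)C)C(C)=O | intermediate
25 | methacrolein (2-methylprop-2-enal) | CC(=C)C=O | starting material
26 | (R)-2-[bis((+)-isopinocampheyl)boryloxy]-3-methyl-3-(trimethylsilyloxy)hexa-1,5-diene | C=CC[C@@](C)(O[Si](C)(C)C)C(=C)OB([C@H]1C[C@H]2C[C@@H]([C@@H]1C)C2(C)C)[C@H]1C[C@H]2C[C@@H]([C@@H]1C)C2(C)C | intermediate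
27 | bis((+)-isopinocampheyl)borinate of (3S,6R)-3-hydroxy-2,6-dimethyl-6-(trimethylsilyloxy)nona-1,8-dien-5-one | C=CC[C@@](C)(O[Si](C)(C)C)C(=O)C[C@H](OB([C@H]1C[C@H]2C[C@@H]([C@@H]1C)C2(C)C)[C@H]1C[C@H]2C[C@@H]([C@@H]1C)C2(C)C)C(C)=C | intermediate
28 | (3S,6R)-3-hydroxy-2,6-dimethyl-6-(trimethylsilyloxy)nona-1,8-dien-5-one | C=CC[C@@](C)(O[Si](C)(C)C)C(=O)C[C@H](O)C(C)=C | intermediate
29 | (3S,6R)-3,6-dihydroxy-2,6-dimethylnona-1,8-dien-5-one | C=CC[C@@](C)(O)C(=O)C[C@H](O)C(C)=C | intermediate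
30 | {[(3S,6R)-3-hydroxy-2,6-dimethyl-5-oxo-6-(prop-2-en-1-yl)oxan-2-yl]methyl}mercury trifluoroacetate (both C2 epimers) | C=CC[C@@]1(C)OC(C)(C[Hg]OC(=O)C(F)(F)F)[C@@H](O)CC1=O | intermediate
31 | (2R,5S)-5-hydroxy-2,6,6-trimethyl-2-(prop-2-en-1-yl)oxan-3-one | C=CC[C@@]1(C)OC(C)(C)[C@@H](O)CC1=O | intermediate
32 | 9-{3-[(2R,5S)-5-(9-borabicyclo[3.3.1]nonan-9-yloxy)-2,6,6-trimethyl-3-oxooxan-2-yl]propyl}-9-borabicyclo[3.3.1]nonane | C(CC[C@@]1(C)OC(C)(C)[C@@H](OB2C3CCCC2CCC3)CC1=O)B1C2CCCC1CCC2 | intermediate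
33 | (2R,5S)-5-hydroxy-2-{(4Z,8E)-10-[2-methoxy-3-methyl-5-(triisopropylsilyloxy)phenyl]-4,8-dimethyl-6-oxodeca-4,8-dien-1-yl}-2,6,6-trimethyloxan-3-one | COc1c(C)cc(O[Si](C(C)C)(C(C)C)C(C)C)cc1C/C=C(\C)CC(=O)/C=C(/C)CCC[C@@]1(C)OC(C)(C)[C@@H](O)CC1=O | intermediate
34 | (2R,5S)-5-hydroxy-2-[(4Z,8E)-10-(5-hydroxy-2-methoxy-3-methylphenyl)-4,8-dimethyl-6-oxodeca-4,8-dien-1-yl]-2,6,6-trimethyloxan-3-one | COc1c(C)cc(O)cc1C/C=C(\C)CC(=O)/C=C(/C)CCC[C@@]1(C)OC(C)(C)[C@@H](O)CC1=O | target

**Summary**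

Total step count: 12.
Longest linear sequence: 7 steps (16 → 34 through steps 6–12; the aryl branch 1 → 34 through steps 1–5, 11 and 12 is also 7).

**Steps most likely to fail, with fallbacks**

Step 3 (hydrozirconation and nickel coupling). The regiochemistry of Zr–H addition to the methyl/benzyl alkyne may be incomplete. Any Cp2Zr(H)Cl carried over would reduce the Weinreb amide. The nickel step may give reduction or homocoupling of 8. The fallback sets out from 7: hydrozirconation as before and quenching with I2 gives {3-[(E)-3-iodobut-2-en-1-yl]-4-methoxy-5-methylphenoxy}triisopropylsilane F1. Miyaura borylation (B2pin2, PdCl2(dppf), KOPh, toluene, 50 °C) gives the alkenyl pinacol boronate F2. Suzuki coupling of F2 with 8 (Pd(OAc)2, P(o-tolyl)3, K3PO4, THF/H2O, rt) keeps the α-bromo amide as the electrophilic α-carbonyl partner and comes back to the route at 10.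

Step 10 (ring closure). The α-keto tertiary alcohol may be too weak a nucleophile, or trifluoroacetic acid and the mercury salt may attack the allyl group or the allylic alcohol. The fallback sets out from 29: iodoetherification with N-iodosuccinimide (MeCN, 0 °C) gives (2R,5S)-5-hydroxy-6-(iodomethyl)-2,6-dimethyl-2-(prop-2-en-1-yl)oxan-3-one F3 (both C6 epimers). Radical reduction of the C–I bond (Bu3SnH, AIBN, benzene, 60 °C, high tin hydride concentration) comes back at 31.

Step 11 (hydroboration and Suzuki coupling). 9-BBN may reduce the ring ketone, and aqueous phosphate may move the C2=C3 alkene of 15 or 33 into conjugation. The fallback sets out from 31: hydroboration with catecholborane catalysed by RhCl(PPh3)3 (the ketone is left alone) gives the bis(catecholboryl) compound F4. Oxidation with NaBO3 gives (2R,5S)-5-hydroxy-2-(3-hydroxypropyl)-2,6,6-trimethyloxan-3-one F5. I2, PPh3 and imidazole (0 °C, primary hydroxyl only) give the primary iodide F6. A base-free nickel-catalysed reductive cross-electrophile coupling of F6 with 15 (NiBr2·DME, 4,4′-di-tert-butyl-2,2′-bipyridine, Mn, DMA, rt) comes back at 33.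

Further compounds
F1 | step 3 | {3-[(E)-3-iodobut-2-en-1-yl]-4-methoxy-5-methylphenoxy}triisopropylsilane | COc1c(C)cc(O[Si](C(C)C)(C(C)C)C(C)C)cc1C/C=C(\C)I
F2 | step 3 | 2-{(Z)-4-[2-methoxy-3-methyl-5-(triisopropylsilyloxy)phenyl]but-2-en-2-yl}-4,4,5,5-tetramethyl-1,3,2-dioxaborolane (boron trans to the benzylic CH2) | COc1c(C)cc(O[Si](C(C)C)(C(C)C)C(C)C)cc1C/C=C(\C)B1OC(C)(C)C(C)(C)O1
F3 | step 10 | (2R,5S)-5-hydroxy-6-(iodomethyl)-2,6-dimethyl-2-(prop-2-en-1-yl)oxan-3-one (both C6 epimers) | C=CC[C@@]1(C)OC(C)(CI)[C@@H](O)CC1=O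
F4 | step 11 | 2-{3-[(2R,5S)-5-(1,3,2-benzodioxaborol-2-yloxy)-2,6,6-trimethyl-3-oxooxan-2-yl]propyl}-1,3,2-benzodioxaborole | C(CC[C@@]1(C)OC(C)(C)[C@@H](OB2Oc3ccccc3O2)CC1=O)B1Oc2ccccc2O1
F5 | step 11 | (2R,5S)-5-hydroxy-2-(3-hydroxypropyl)-2,6,6-trimethyloxan-3-one | OCCC[C@@]1(C)OC(C)(C)[C@@H](O)CC1=O
F6 | step 11 | (2R,5S)-5-hydroxy-2-(3-iodopropyl)-2,6,6-trimethyloxan-3-one | ICCC[C@@]1(C)OC(C)(C)[C@@H](O)CC1=O
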